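The readings stem from a simulated flask with made-up constants, noise included.

Early times were where I looked first, for two rates and their ratio: that of making links and that of making rings.

| setting | ochre | amber | green | dawn | autumn | summer | dusk | noon |
|---|---|---|---|---|---|---|---|---|
| first end groups | 10 mM | 5 mM | 7.5 mM | 10 mM (fed, over 3.0 h) | 10 mM | 10 mM | 10 mM | 10 mM |
| second end groups | 0.90 equiv | 0.90 equiv | 0.90 equiv | 0.900 equiv | 0.900 equiv (fed, over 12 h) | 0.900 equiv (fed, over 12 h) | 0.900 equiv | 0.900 equiv |
| temperature | 35 °C | 50 °C | 35 °C | 50 °C |  | 50 °C | 50 °C |  |
| remark | run made earlier | run made earlier | run made earlier | all else is in the flask from the start; the feed brings no volume worth counting | the addition at 30 °C, then warmed to 50 °C; the feed brings no volume worth counting | all else is in the flask from the start; the feed brings no volume worth counting | everything together at the start | everything together at the start at 30 °C, warmed to 50 °C at 12 h |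
| time |  |  |  | 2.5 d | 2.5 d | 2.5 d | 2.5 d | 2.5 d |

- ochre (time / d: links / %, rings / %): 0.833: 35, 4; 1.67: 37, 10; 2.00: 35, 15; 4.00: 37, 19
- amber (time / h: links / %, rings / %): 6.00: 18, 15; 15.0: 20, 36; 30.0: 23, 53; 50.0: 17, 52
- green (time / d: links / %, rings / %): 0.333: 15, 2; 0.625: 24, 4; 1.67: 32, 11; 4.00: 39, 17

(scatter of a reading: 2 percentage points)



1. the flask that comes out highest in share of links in links plus rings, or "all alike" when all lie within 1.5 percentage points (dawn / autumn / summer / dusk / noon / all alike)
2. share of links in links plus rings at the end, dawn
3. share of links in links plus rings at the end, autumn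
4. share of links in links plus rings at the end, summer
5. share of links in links plus rings at the end, dusk
6. share of links in links plus rings at the end, noon

At 1.67 d the ochre run, charged at 10 mM, stood at 10% rings and the green run, charged at 7.5 mM, at 11%, alike within the scatter, so I wrote ring making as first order, k_r[A], with [A] the first end groups; links stood at 37% against 32%, higher at the higher charge, so I wrote k_l[A][B], with [B] the second end groups. Then [A] cancels, and the selectivity factor, links made per ring, is S = [B]/c×. The amber run at 50 °C gave 18% links and 15% rings at 6.00 h, so on its charged [B] I read 3.75 mM as c×, the crossover concentration, the [B] at which both rates are equal. The same reading on the ochre run at 35 °C gave 1.03 mM, less than at the warmer temperature.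

Dusk starts at 9.00 mM, so S is 2.40. I therefore expected dawn, where the fed species cancels, beside dusk, summer, with [B] fed slowly, below it, and noon, with full [B] in the cold hours, as the highest.

The forecast chose autumn, giving dawn 41%, autumn 49%, summer 42%, dusk 40% and noon 43%, in the words “Summer and dawn should differ little from dusk.” We parted on summer.

Noon came out highest at 41.7%, with dawn 35.1%, autumn 38.3%, summer 21.2% and dusk 34.9%. Summer held 41.1% of its second end groups at the end of the feed, which is 3.70 mM, close to c×, so by that reading of c× the estimate of S for summer at that moment is 0.987.

    first end groups + second end groups → rings, rate k1*[first end groups] as long as [second end groups] is above zero (k = 0.0380 h⁻¹, Ea = 115 kJ mol⁻¹)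
    first end groups + second end groups → links (k = 12.0 M⁻¹ h⁻¹, Ea = 61.0 kJ mol⁻¹)
    second end groups + links → over-reaction product (k = 6.40 M⁻¹ h⁻¹, Ea = 58.0 kJ mol⁻¹)
    links ⇌ isomer of the product (K = 1.60, k = 0.0120 h⁻¹, Ea = 106 kJ mol⁻¹, ΔH = 27.0 kJ mol⁻¹)
    (constants at 50 °C)

A neighbouring flask, the same as noon but with 25 mM of first end groups, starts at 22.5 mM, so c× gives S of 6.00 at the warm temperature, against 2.40 for noon's charge. Its computed share was 61.4%, higher than noon's.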